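The constants used here are assumed; what happens was integrated by code.

Turning L.E into L.Z and back leaves the sum of the two unchanged, and with an equilibrium constant of one it ends at an even split.

    2 L → L2 (k1 = 180 M⁻¹ s⁻¹, Ea1 = 39.0 kJ mol⁻¹)
    L + E → L.E (k2 = 2600 M⁻¹ s⁻¹, Ea2 = 44.0 kJ mol⁻¹)
    L + Z → L.Z (k3 = 1400 M⁻¹ s⁻¹, Ea3 = 44.0 kJ mol⁻¹)
    L.E ⇌ L.Z (k4 = 0.20 s⁻¹, Ea4 = 73.0 kJ mol⁻¹)
    Q ⇌ L, rate k5*(cs5 - [L]) while solid is left; crystals form when [L] > cs5 (cs5 = 0.33 mM, k5 = 0.56 s⁻¹)
    (constants at 35 °C)

all flasks: E 0.0010 M; Q 2.00 equiv; Z 0.0010 M; time 25 s
- maple: at 20 °C until 8.0 s, from then on at 50 °C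
- birch: temperature 20 °C
- ash: temperature 35 °C
- larch: temperature 50 °C

- L is single-handed; E and Z are mirror images of each other, charged as a racemate, each of them at the stated concentration
- a doubled species enters its step squared and goes two at a time
- Q is a solid; its amount is given per volume of the solution
- the list of constants is for 35 °C, to be carried to other temperatures by the activation energies
- at the start none of Q is in solution
- the handed part of L does not stay in what it makes, so the products of the two hands are mirror images too

* the flask with the highest share of L.E in all that became L.E or L.Z ("all alike" if they lie within 1.5 percentage points) (maple / birch / ash / larch / all alike)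
* share of L.E in all that became L.E or L.Z, maple
* share of L.E in all that became L.E or L.Z, birch
* share of L.E in all that became L.E or L.Z, ash
* share of L.E in all that became L.E or L.Z, larch

*Where must the share of L.E end?* At a fraction of 0.5, the answer under thermodynamic control, whichever enantiomer L attacked first.

*Where does it start?* Under kinetic control, with a selectivity factor of 1.86, because 2600 M⁻¹ s⁻¹ stands above 1400 M⁻¹ s⁻¹. So the first product is 65.0 % L.E.

*How fast does it go from one to the other?* Both directions close the gap between L.E and L.Z at once. At 50 °C the rate constant is 0.751 s⁻¹, so the gap halves in 0.462 s. That time, the natural logarithm of two over twice the rate constant, is the relaxation half-life.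

*What does that mean for maple?* Maple is hot from 8.0 s to 25 s, which is 36.8 relaxation half-lives, so I expect an even split there and in larch.

*And the weak spot?* Birch, at 20 °C. There the relaxation half-life is 7.45 s, and 25 s holds 3.36 of them. An excess formed at the very start shrinks to 1.5 percentage points.

*Is that the deviation in birch?* No, it is a size, not a reckoned value. Product formed late comes from a remainder richer in Z, since E is taken faster, at 2600 M⁻¹ s⁻¹ against 1400 M⁻¹ s⁻¹, and that pulls the other way. I leave the sign open, put birch within 1.5 points of even, and answer all alike.

The forecast says all alike, with 49.95 % for maple, 49.1 % for birch, 49.8 % for ash and 49.97 % for larch, on the ground that, birch apart, relaxation “wipes out the early excess of L.E”.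

The simulation gives all alike: maple 50.0 %, birch 49.2 %, ash 49.8 %, larch 50.0 %.

In maple the relaxation half-life of 0.462 s stands against 17.0 s at the second temperature, and at 25.0 s the flask holds L.E 48.5 % and L.Z 48.5 % of the E and Z together charged. The neighbour of maple with 0.500 equiv of Q has the same 0.462 s over the same heated stretch, and at 25.0 s it holds Z 40.9 %, more than E at 34.4 %, with L.E 12.4 % beside L.Z 12.4 %, a share of 50.0 %.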